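**Retrosynthetic overview**
1. The strategy rests on the δ-lactone ring O–C2(=O)–C1–C10–C9–C8 with C17 on C8, C20 on C10 and C11 on C9: atom for atom this is a 4,6-dimethyl-2-pyranone-5-carboxylate (isodehydroacetic acid), so the lactone ring is bought, not made.
2. Key disconnection C5–C10 and C7–C8: the cyclohexane ring (C5–C10) is the second ring, closed across the pyranone by a catalytic asymmetric double Michael addition of di-tert-butyl 3-oxoglutarate (C5–C6–C7) to give the 2-oxabicyclo[3.3.1]nonane-3,7-dione.
3. C4–C5: the C(CH3)2CO2R arm is put on C5 by radical tert-alkylation of an enol silane; regiocontrol comes from a transient E1cB opening of the lactone (C7 becomes sp2), and acid re-closes the lactone.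
4. C11–C12 and C13–C16: Mukaiyama aldol of the C11 aldehyde with the enol silane of methyl vinyl ketone, then chelation-controlled methyl addition.
5. C6 is reduced from the exo face and silylated early; at the end the C3 allyl ester is cleaved before the C6 silyl ether, so the γ-hydroxy acid never sits next to an ester or an acid catalyst.

Key step: step 2

Remark: locants follow the labdane-type numbering of the target: C15=C14–C13(C16)(OH)–C12–C11(OH)–C9; ring carbons C5–C10; lactone C10–C1–C2(=O)–O–C8; C17 on C8, C20 on C10, C4(C18)(C19)–C3O2H on C5. The target is (5R,6R,8S,9S,10R,11S,13R).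
Assumption: the quinine-derived squaramide is taken to give the (8S,10R) series in step 2; if the sense of induction is the opposite, its quinidine-derived pseudo-enantiomer is used with no other change.

Step 1
Reactants: 1 isodehydroacetic acid (4,6-dimethyl-2-oxo-2H-pyran-5-carboxylic acid); 2 4-methoxybenzyl chloride
Product: 3 4-methoxybenzyl 4,6-dimethyl-2-oxo-2H-pyran-5-carboxylate
Conditions: K2CO3, DMF, 25 °C
Reagents that add atoms: none
Why: Carboxylate O-alkylation (SN2) by the benzylic chloride should esterify the acid without touching the pyranone, and no stereocentre is formed.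

Step 2
Reactants: 3 4-methoxybenzyl 4,6-dimethyl-2-oxo-2H-pyran-5-carboxylate; 4 di-tert-butyl 3-oxopentanedioate
Product: 6 bicyclic triester 9-(4-methoxybenzyl) 6,8-di-tert-butyl 1,5-dimethyl-3,7-dioxo-2-oxabicyclo[3.3.1]nonane-6,8,9-tricarboxylate (C8 C9 C10 as in the target; ester groups on C5 and C7 equatorial and cis to the lactone bridge), via dihydropyranone mono-adduct 5 (not isolated)
Conditions: quinine-derived 3,5-bis(trifluoromethyl)phenyl squaramide (10 mol %), PhMe, 4 Å MS, 40 °C
Reagents that add atoms: none
Why: Proposed new method: the quinuclidine nitrogen of the catalyst deprotonates 4 while the squaramide N–H bonds hold the lactone carbonyl of 3, so that the soft β-keto ester carbon C5 adds to C10 (β to the lactone C=O) on the catalyst-selected face and, after proton transfer to C1, gives the 3,4-dihydropyranone 5, whose C8=C9 bond is a β-acyloxy acrylate activated by the C11 ester; the second β-keto ester carbon C7 then adds to C8 and closes the cyclohexanone ring in a 6-endo-trig Michael cyclisation across the intact lactone. The closest known reactions are the [3+3] double Michael annulations of 3-oxoglutarate diesters with bis-acceptors and the conjugate additions of stabilised carbanions to 2-pyranones, which normally end in ring opening and aromatisation; here the quaternary C10 makes aromatisation impossible. C10 is set by the catalyst, C8 by the three-atom C5–C6–C7 tether, which can reach only the face of C8 syn to the new C5–C10 bond (hence the cis bridge), C9 by protonation and base-mediated equilibration that place the C11 ester on the lactone side, equatorial on the new ring, and C5 and C7 are enolisable β-keto ester centres that settle equatorial and are erased in step 3. The step needs conjugate addition to win over acyl attack at C2, which the soft, doubly stabilised enolate and hydrogen-bond rather than metal activation should favour, and because 4 is symmetrical the same constitution results whichever of C10 and C8 is attacked first. Should the C7 or C9 enolate expel the lactone oxygen, the resulting enone acid is carried into step 3, where acid should re-close the lactone by oxa-Michael addition.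

Step 3
Reactants: 6 bicyclic triester
Product: 8 keto-lactone acid 1,5-dimethyl-3,7-dioxo-2-oxabicyclo[3.3.1]nonane-9-carboxylic acid (C8 C9 C10 as in the target), via tricarboxylic acid 7 (not isolated)
Conditions: TFA/CH2Cl2 1:1, anisole, 0 → 25 °C
Reagents that add atoms: none
Why: Acidolysis should remove the two tert-butyl esters and the 4-methoxybenzyl ester (anisole traps the benzylic cation), the two β-keto acids of 7 lose CO2 at room temperature through the usual cyclic transition state so that C5 and C7 become CH2, the C11 acid is not β to a ketone and stays, and the acidic medium keeps the lactone closed or re-closes it, so that C8, C9 and C10 are carried through unchanged.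

Step 4
Reactants: 8 keto-lactone acid
Product: 10 ring-opened tris(trimethylsilyl) dienol ether: trimethylsilyl 2,6-dimethyl-6-[2-oxo-2-(trimethylsilyloxy)ethyl]-4-(trimethylsilyloxy)cyclohexa-2,4-diene-1-carboxylate (C9 and C10 as in the target), via trilithium dienolate 9 (not isolated)
Conditions: LDA (3.3 equiv), THF, −78 → −40 °C; TMSCl, −78 → 0 °C; pentane, filtration under argon
Reagents that add atoms: chlorotrimethylsilane, C[Si](C)(C)Cl
Why: LDA should first form the C11 carboxylate, which shields C9–H, then remove the axial C7–H that is anti-periplanar to the C8–O bond so that the β-acyloxy ketone opens by E1cB to the cyclohexenone carboxylate in which C7 is sp2, and the third equivalent can then enolise only toward C5 (kinetic α′-deprotonation of a cyclohexenone), silylation giving the cross-conjugated dienol silyl ether with C9 and C10 untouched; any closed-ring C5 enol ether formed by direct C5 deprotonation reacts at the same carbon in step 5 and converges in step 6.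

Step 5
Reactants: 10 tris(trimethylsilyl) dienol ether; 11 prop-2-en-1-yl 2-bromo-2-methylpropanoate
Product: 13 enone diacid 6-(carboxymethyl)-2,6-dimethyl-4-oxo-5-[2-methyl-1-oxo-1-(prop-2-en-1-yloxy)propan-2-yl]cyclohex-2-ene-1-carboxylic acid (C9 and C10 as in the target; C5 a mixture), via bis(trimethylsilyl) ester 12 (not isolated)
Conditions: fac-Ir(ppy)3 (1 mol %), MeCN, blue LEDs, 25 °C; aq citric acid, 0 °C
Reagents that add atoms: none
Why: In this photoredox radical alkylation of an enol silane the excited iridium catalyst should reduce the tertiary bromide 11 to the electrophilic 2-(allyloxycarbonyl)prop-2-yl radical, which adds to the CH terminus C5 of the electron-rich 2-silyloxydiene, oxidation of the resulting silyloxyallyl radical and loss of the silyl group restore the enone, and cold aqueous acid cleaves the silyl esters; the C5 configuration is left open here because it is set in step 6.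

Step 6
Reactants: 13 enone diacid
Product: 14 keto-lactone acid 6-[2-methyl-1-oxo-1-(prop-2-en-1-yloxy)propan-2-yl]-1,5-dimethyl-3,7-dioxo-2-oxabicyclo[3.3.1]nonane-9-carboxylic acid (C5 C8 C9 C10 as in the target)
Conditions: TsOH·H2O (20 mol %), MeCN, 25 °C
Reagents that add atoms: none
Why: Acid-catalysed intramolecular oxa-Michael addition of the C2 acid to C8 of the enone should re-form the bridged δ-lactone (the six-membered closure can only reach the face of C8 syn to the C10 acetic acid arm, so C8 follows from C10), while C5 epimerises through the enol to the isomer with the bulky arm equatorial and cis to the lactone bridge, as in the target, and the temperature is kept low because the open form is a vinylogous β-keto acid that could lose CO2 on heating.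

Step 7
Reactants: 14 keto-lactone acid
Product: 15 endo alcohol 7-hydroxy-6-[2-methyl-1-oxo-1-(prop-2-en-1-yloxy)propan-2-yl]-1,5-dimethyl-3-oxo-2-oxabicyclo[3.3.1]nonane-9-carboxylic acid (C6–OH cis to the lactone bridge and to the C5 arm; C5 C6 C8 C9 C10 as in the target)
Conditions: NaBH4, CeCl3·7H2O, MeOH/THF, −78 °C; AcOH quench
Reagents that add atoms: none
Why: In this Luche reduction the lactone bridge blocks the endo face of C6, so hydride should enter from the exo face and give the endo alcohol cis to the bridge and to the C5 arm (6R), and the cold, near-neutral medium avoids both E1cB opening of the β-acyloxy ketone and lactonisation of the new hydroxyl onto the hindered allyl ester.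

Step 8
Reactants: 15 endo alcohol
Product: 17 silyl ether acid 7-(triethylsilyloxy)-6-[2-methyl-1-oxo-1-(prop-2-en-1-yloxy)propan-2-yl]-1,5-dimethyl-3-oxo-2-oxabicyclo[3.3.1]nonane-9-carboxylic acid (stereocentres as in 15), via bis(triethylsilyl) compound 16 (not isolated)
Conditions: TESOTf, 2,6-lutidine, CH2Cl2, −78 → 0 °C; aq citric acid/THF, 0 °C
Reagents that add atoms: triethylsilyl trifluoromethanesulfonate, CC[Si](CC)(CC)OS(=O)(=O)C(F)(F)F
Why: The silyl triflate with a hindered pyridine base should silylate both the hindered secondary alcohol and the acid, and the labile silyl ester of 16 is hydrolysed on mild aqueous work-up, which leaves O6 masked so that it can neither attack the allyl ester nor be acylated in the following steps.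

Step 9
Reactants: 17 silyl ether acid
Product: 19 aldehyde 9-formyl-7-(triethylsilyloxy)-1,5-dimethyl-3-oxo-2-oxabicyclo[3.3.1]nonan-6-yl dimethylacetic acid allyl ester (prop-2-en-1-yl 2-methyl-2-[…]propanoate; stereocentres as in 17), via acid chloride 18 (not isolated)
Conditions: 1-chloro-N,N,2-trimethylprop-1-en-1-amine, CH2Cl2, 0 °C; LiAlH(OtBu)3, THF, −78 °C
Reagents that add atoms: none
Why: The α-chloro enamine should convert the hindered C11 acid into the acid chloride under neutral conditions, and LiAlH(OtBu)3 at −78 °C reduces an acid chloride to the aldehyde without touching the lactone, the neopentylic allyl ester or the silyl ether, C9 not being enolised.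

Step 10
Reactants: 19 aldehyde; 20 2-(trimethylsilyloxy)buta-1,3-diene
Product: 21 β-hydroxy enone prop-2-en-1-yl 2-{9-[(1S)-1-hydroxy-3-oxopent-4-en-1-yl]-1,5-dimethyl-3-oxo-7-(triethylsilyloxy)-2-oxabicyclo[3.3.1]nonan-6-yl}-2-methylpropanoate (11S; ring stereocentres as in 19)
Conditions: BF3·OEt2, CH2Cl2, −78 °C; aq NaHCO3
Reagents that add atoms: none
Why: This Mukaiyama aldol addition runs under non-basic Lewis acid conditions (no β-elimination of the C8 oxygen from the aldehyde), and in the open Felkin–Anh transition state the bulkier C10 flank (C1H2, C20 and the arm-bearing C5) should lie anti to the nucleophile while the carbonyl oxygen sits over the oxygen-bearing C8 flank, so that the CH2 terminus of the silyl dienol ether attacks from the exposed outer face past H9 and gives the 11S alcohol.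

Step 11
Reactants: 21 β-hydroxy enone
Product: 22 diol prop-2-en-1-yl 2-{9-[(1S,3R)-1,3-dihydroxy-3-methylpent-4-en-1-yl]-1,5-dimethyl-3-oxo-7-(triethylsilyloxy)-2-oxabicyclo[3.3.1]nonan-6-yl}-2-methylpropanoate (11S 13R; ring stereocentres as in 19)
Conditions: MeMgBr (3 equiv), CH2Cl2/Et2O, −78 °C; aq NH4Cl
Reagents that add atoms: methylmagnesium bromide, C[Mg]Br
Why: In this chelation-controlled 1,2-addition the first equivalent of the Grignard reagent forms the C11 magnesium alkoxide, which chelates the C13 ketone in a six-membered half-chair with the C9 substituent pseudo-equatorial, and methyl should add axially on the face anti to that substituent, so that vinyl stays equatorial and the 1,3-syn (11S,13R) diol results.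

Step 12
Reactants: 22 diol
Product: 23 acid 2-{9-[(1S,3R)-1,3-dihydroxy-3-methylpent-4-en-1-yl]-1,5-dimethyl-3-oxo-7-(triethylsilyloxy)-2-oxabicyclo[3.3.1]nonan-6-yl}-2-methylpropanoic acid
Conditions: Pd(PPh3)4 (5 mol %), morpholine, THF, 25 °C
Reagents that add atoms: none
Why: In this Tsuji–Trost deallylation zerovalent palladium ionises the allyl ester and morpholine captures the allyl fragment under neutral conditions that should leave the lactone, the vinyl group and the non-activated tertiary allylic alcohol alone, and the free C3 acid cannot lactonise because O6 is still silylated.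

Step 13
Reactants: 23 acid
Product: 24 target CNP0297019.1 (5R,6R,8S,9S,10R,11S,13R)
Conditions: TBAF, AcOH, THF, 0 °C; pH 6 phosphate buffer, 0 °C, rapid extraction
Reagents that add atoms: none
Why: Buffered fluoride should cleave the Si–O bond while C3 is present as its carboxylate, which the freed C6 hydroxyl cannot attack, and the near-neutral medium and cold pH 6 work-up avoid γ-lactonisation, translactonisation and opening of the δ-lactone, no stereocentre being touched.

**Compound list**
1 | isodehydroacetic acid (4,6-dimethyl-2-oxo-2H-pyran-5-carboxylic acid) | CC1=CC(=O)OC(C)=C1C(=O)O | starting material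
2 | 4-methoxybenzyl chloride | COc1ccc(CCl)cc1 | starting material
3 | 4-methoxybenzyl 4,6-dimethyl-2-oxo-2H-pyran-5-carboxylate | CC1=CC(=O)OC(C)=C1C(=O)OCc1ccc(OC)cc1 | intermediate
4 | di-tert-butyl 3-oxopentanedioate (di-tert-butyl 3-oxoglutarate) | CC(C)(C)OC(=O)CC(=O)CC(=O)OC(C)(C)C | starting material
5 | mono-Michael adduct: 4-methoxybenzyl 4-(1,5-di-tert-butoxy-1,3,5-trioxopentan-2-yl)-4,6-dimethyl-2-oxo-3,4-dihydro-2H-pyran-5-carboxylate, C10 as in the target, C5 unassigned | CC1=C(C(=O)OCc2ccc(OC)cc2)[C@@](C)(C(C(=O)OC(C)(C)C)C(=O)CC(=O)OC(C)(C)C)CC(=O)O1 | intermediate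
6 | 9-(4-methoxybenzyl) 6,8-di-tert-butyl 1,5-dimethyl-3,7-dioxo-2-oxabicyclo[3.3.1]nonane-6,8,9-tricarboxylate, C8, C9, C10 as in the target, C5 and C7 esters equatorial | O=C(OCc1ccc(OC)cc1)[C@@H]1[C@]2(C)CC(=O)O[C@@]1(C)[C@@H](C(=O)OC(C)(C)C)C(=O)[C@H]2C(=O)OC(C)(C)C | intermediate
7 | 1,5-dimethyl-3,7-dioxo-2-oxabicyclo[3.3.1]nonane-6,8,9-tricarboxylic acid, stereocentres as in 6 | O=C(O)[C@@H]1[C@]2(C)CC(=O)O[C@@]1(C)[C@@H](C(=O)O)C(=O)[C@H]2C(=O)O | intermediate
8 | 1,5-dimethyl-3,7-dioxo-2-oxabicyclo[3.3.1]nonane-9-carboxylic acid, C8, C9, C10 as in the target | O=C(O)[C@@H]1[C@]2(C)CC(=O)O[C@@]1(C)CC(=O)C2 | intermediate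
9 | trilithium salt of the ring-opened enone diacid: 6-(carboxylatomethyl)-2,6-dimethyl-4-oxidocyclohexa-2,4-diene-1-carboxylate, C9 and C10 as in the target | [Li+].[Li+].[Li+].[O-]C(=O)C[C@]1(C)C=C([O-])C=C(C)[C@@H]1C([O-])=O | intermediate
10 | trimethylsilyl 2,6-dimethyl-6-[2-oxo-2-(trimethylsilyloxy)ethyl]-4-(trimethylsilyloxy)cyclohexa-2,4-diene-1-carboxylate, C9 and C10 as in the target | C[Si](C)(C)OC(=O)C[C@]1(C)C=C(O[Si](C)(C)C)C=C(C)[C@@H]1C(=O)O[Si](C)(C)C | intermediate
11 | prop-2-en-1-yl 2-bromo-2-methylpropanoate (allyl 2-bromoisobutyrate) | C=CCOC(=O)C(C)(C)Br | starting material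
12 | bis(trimethylsilyl) ester of 13 | C[Si](C)(C)OC(=O)C[C@]1(C)C(C(C)(C)C(=O)OCC=C)C(=O)C=C(C)[C@@H]1C(=O)O[Si](C)(C)C | intermediate
13 | 6-(carboxymethyl)-2,6-dimethyl-4-oxo-5-[2-methyl-1-oxo-1-(prop-2-en-1-yloxy)propan-2-yl]cyclohex-2-ene-1-carboxylic acid, C9 and C10 as in the target, C5 a mixture | OC(=O)C[C@]1(C)C(C(C)(C)C(=O)OCC=C)C(=O)C=C(C)[C@@H]1C(=O)O | intermediate
14 | 6-[2-methyl-1-oxo-1-(prop-2-en-1-yloxy)propan-2-yl]-1,5-dimethyl-3,7-dioxo-2-oxabicyclo[3.3.1]nonane-9-carboxylic acid, C5, C8, C9, C10 as in the target | O=C(O)[C@@H]1[C@]2(C)CC(=O)O[C@@]1(C)CC(=O)[C@H]2C(C)(C)C(=O)OCC=C | intermediate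
15 | 7-hydroxy compound from 14, C6–OH endo (cis to the lactone bridge and to the C5 arm) | O=C(O)[C@@H]1[C@]2(C)CC(=O)O[C@@]1(C)C[C@@H](O)[C@H]2C(C)(C)C(=O)OCC=C | intermediate
16 | triethylsilyl ester of 17 | CC[Si](CC)(CC)OC(=O)[C@@H]1[C@]2(C)CC(=O)O[C@@]1(C)C[C@@H](O[Si](CC)(CC)CC)[C@H]2C(C)(C)C(=O)OCC=C | intermediate
17 | 7-(triethylsilyloxy) acid: C6–OSiEt3, C11 acid, C3 allyl ester, stereocentres as in 15 | O=C(O)[C@@H]1[C@]2(C)CC(=O)O[C@@]1(C)C[C@@H](O[Si](CC)(CC)CC)[C@H]2C(C)(C)C(=O)OCC=C | intermediate
18 | C11 acid chloride of 17 | O=C(Cl)[C@@H]1[C@]2(C)CC(=O)O[C@@]1(C)C[C@@H](O[Si](CC)(CC)CC)[C@H]2C(C)(C)C(=O)OCC=C | intermediate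
19 | C11 aldehyde: prop-2-en-1-yl 2-[9-formyl-1,5-dimethyl-3-oxo-7-(triethylsilyloxy)-2-oxabicyclo[3.3.1]nonan-6-yl]-2-methylpropanoate, stereocentres as in 17 | O=C[C@@H]1[C@]2(C)CC(=O)O[C@@]1(C)C[C@@H](O[Si](CC)(CC)CC)[C@H]2C(C)(C)C(=O)OCC=C | intermediate
20 | 2-(trimethylsilyloxy)buta-1,3-diene | C=CC(=C)O[Si](C)(C)C | starting material
21 | (11S)-β-hydroxy vinyl ketone: prop-2-en-1-yl 2-{9-[(1S)-1-hydroxy-3-oxopent-4-en-1-yl]-1,5-dimethyl-3-oxo-7-(triethylsilyloxy)-2-oxabicyclo[3.3.1]nonan-6-yl}-2-methylpropanoate | C=CC(=O)C[C@H](O)[C@@H]1[C@]2(C)CC(=O)O[C@@]1(C)C[C@@H](O[Si](CC)(CC)CC)[C@H]2C(C)(C)C(=O)OCC=C | intermediate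
22 | (11S,13R)-diol, C3 allyl ester, C6 triethylsilyl ether | C=C[C@](C)(O)C[C@H](O)[C@@H]1[C@]2(C)CC(=O)O[C@@]1(C)C[C@@H](O[Si](CC)(CC)CC)[C@H]2C(C)(C)C(=O)OCC=C | intermediate
23 | (11S,13R)-diol, C3 free acid, C6 triethylsilyl ether | C=C[C@](C)(O)C[C@H](O)[C@@H]1[C@]2(C)CC(=O)O[C@@]1(C)C[C@@H](O[Si](CC)(CC)CC)[C@H]2C(C)(C)C(=O)O | intermediate
24 | CNP0297019.1, (5R,6R,8S,9S,10R,11S,13R) | C=C[C@](C)(O)C[C@H](O)[C@@H]1[C@]2(C)CC(=O)O[C@@]1(C)C[C@@H](O)[C@H]2C(C)(C)C(=O)O | target

**Step count**
Total steps: 13. Longest linear sequence: 13 steps (1 → 24); 2, 4, 11 and 20 are bought.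

**Steps most likely to fail**

Step 2 (key step). The first conjugate addition may not take place at all on the weakly electrophilic, partly aromatic pyranone, because it must build a quaternary centre. Alternatively, attack at C8 may be followed by irreversible ring opening and condensation instead of the second Michael closure. The fallback uses known chemistry only, sets out from 4 and comes back at 8. Benzyl acetoacetate and acetaldehyde are condensed (piperidine, AcOH cat.) to benzyl 2-ethylidene-3-oxobutanoate F1. Compound 4 adds to F1 and the adduct closes by aldol addition of its second active methylene onto the acetyl group (piperidine, EtOH), the classical alkylidene acetoacetate ketol annulation, to give the ketol triester F2. TFA removes the tert-butyl esters, both β-keto acids lose CO2 and the tertiary alcohol eliminates, giving racemic benzyl 2,6-dimethyl-4-oxocyclohex-2-ene-1-carboxylate F3. Hosomi–Sakurai allylation (allyltrimethylsilane, TiCl4, CH2Cl2, −78 °C) at the methyl-bearing β-carbon builds the quaternary C10 in the allyl ketone F4. RuCl3 (cat.)/NaIO4 cleaves the allyl group to the acetic acid arm of the keto acid F5. IBX (DMSO, 70 °C) dehydrogenates the ketone toward C7–C8 only, since C10 bears no hydrogen, and gives the enone acid F6. TsOH closes the lactone as in step 6, with C9 equilibrating through the dienol, to the racemic benzyl ester keto-lactone F7. Hydrogenolysis (H2, Pd/C, EtOAc) gives the racemic keto-lactone acid F8, which is resolved by chromatography on a chiral stationary phase to 8.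

Step 5. Addition of the tertiary radical to C5, which lies next to the quaternary C10, may be too slow, so that reduction or dimerisation of the radical takes over. The fallback sets out from 8 and comes back at 13, and replaces the halide/photocatalyst manifold by oxidative cross-coupling of two preformed enolates. The trilithium dienolate 9 (from 8 and LDA as in step 4) and the lithium enolate of prop-2-en-1-yl 2-methylpropanoate (LDA, THF, −78 °C) are mixed and oxidised with Fe(acac)3 (THF, −78 → 0 °C). Cold aqueous acid work-up then gives 13 directly, and no new compound is made on the way.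

Step 10. Facial selectivity may be poor, because the two flanks of the aldehyde (C8 and C10) differ little and substrate control may not discriminate well; the β-hydroxy enone may also cyclise by oxa-Michael addition under the Lewis acid. The fallback sets out from 19 and comes back at 21, and moves the control of C11 to an auxiliary. The divalent tin enolate of (R)-3-acetyl-4-isopropyl-1,3-thiazolidine-2-thione (Sn(OTf)2, N-ethylpiperidine, CH2Cl2, −78 °C; the enantiomer that the tin-chelated chair transition state predicts for 11S) adds to 19 to give the N-acyl thiazolidinethione aldol adduct F9. MeNHOMe·HCl and imidazole (CH2Cl2, 25 °C) displace the auxiliary to give the N-methoxy-N-methylamide F10. Vinylmagnesium bromide (THF, −78 → 0 °C, inverse quench into cold buffer) then gives 21.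

Further compounds
F1 | step 2 | benzyl 2-ethylidene-3-oxobutanoate | CC=C(C(C)=O)C(=O)OCc1ccccc1
F2 | step 2 | 1-benzyl 3,5-di-tert-butyl 6-hydroxy-2,6-dimethyl-4-oxocyclohexane-1,3,5-tricarboxylate (racemic, mixture of diastereomers) | CC1(O)C(C(=O)OCc2ccccc2)C(C)C(C(=O)OC(C)(C)C)C(=O)C1C(=O)OC(C)(C)C
F3 | step 2 | benzyl 2,6-dimethyl-4-oxocyclohex-2-ene-1-carboxylate (racemic) | CC1=CC(=O)CC(C)C1C(=O)OCc1ccccc1
F4 | step 2 | benzyl 2,6-dimethyl-4-oxo-2-(prop-2-en-1-yl)cyclohexane-1-carboxylate (racemic) | C=CCC1(C)CC(=O)CC(C)C1C(=O)OCc1ccccc1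
F5 | step 2 | 2-[2-(benzyloxycarbonyl)-1,3-dimethyl-5-oxocyclohexyl]acetic acid (racemic) | OC(=O)CC1(C)CC(=O)CC(C)C1C(=O)OCc1ccccc1
F6 | step 2 | 2-[6-(benzyloxycarbonyl)-1,5-dimethyl-3-oxocyclohex-4-en-1-yl]acetic acid (racemic) | OC(=O)CC1(C)CC(=O)C=C(C)C1C(=O)OCc1ccccc1
F7 | step 2 | rac-benzyl 1,5-dimethyl-3,7-dioxo-2-oxabicyclo[3.3.1]nonane-9-carboxylate (relative configuration as in 8) | O=C(OCc1ccccc1)[C@@H]1[C@]2(C)CC(=O)O[C@@]1(C)CC(=O)C2
F8 | step 2 | rac-1,5-dimethyl-3,7-dioxo-2-oxabicyclo[3.3.1]nonane-9-carboxylic acid (racemate of 8) | O=C(O)[C@@H]1[C@]2(C)CC(=O)O[C@@]1(C)CC(=O)C2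
F0 | step 5 | none | none
F9 | step 10 | (11S)-aldol adduct of 19 with (R)-3-acetyl-4-isopropyl-1,3-thiazolidine-2-thione | S=C1SC[C@@H](C(C)C)N1C(=O)C[C@H](O)[C@@H]1[C@]2(C)CC(=O)O[C@@]1(C)C[C@@H](O[Si](CC)(CC)CC)[C@H]2C(C)(C)C(=O)OCC=C
F10 | step 10 | (11S)-β-hydroxy N-methoxy-N-methylamide | CON(C)C(=O)C[C@H](O)[C@@H]1[C@]2(C)CC(=O)O[C@@]1(C)C[C@@H](O[Si](CC)(CC)CC)[C@H]2C(C)(C)C(=O)OCC=C
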